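## Structural features

The target 24 is a 2′,4′,6′-trihydroxydihydrochalcone. Ring A (the phloroglucinol ring, C1′–C6′) carries the 3-(4-methoxyphenyl)propanoyl chain (ring B) on C1′, hydroxyl groups on C2′, C4′ and C6′, hydrogen on C5′, and a 1,4-diaryl-2,3-dimethylbutyl chain on C3′. In that chain C1 is a methine bonded to ring A, ring C (4-hydroxyphenyl) and C2; C2 and C3 each carry one methyl group; C4 is a methylene bonded to ring D (4-hydroxyphenyl). C1 (S), C2 (R) and C3 (S) are three contiguous stereocentres bearing only carbon and hydrogen in an open chain. In the zigzag C1–C4 the two methyl groups are syn (the threo series of 8–8′ lignans) and ring C is anti to the C2 methyl. Fragile points are the electron-rich ring A (oxidation, multiple substitution), the C1–C3′ bond (benzylic to two donor-substituted rings, so acid can ionise it and scramble C1), and the need to free five phenols while the methyl ether of ring B stays. The real difficulty is the stereotriad: no heteroatom or carbonyl sits on or next to C1–C3 in the target, so nothing in the final structure can direct or correct these centres, and C1 hangs on a ring carbon flanked by two oxygens. The key step exploits two facts. C2 and C3 both bear a methyl group, so C2–C3 is the central bond of a 2,3-disubstituted succinic acid in reduced form. The methyl carbon on C2 is in a 1,5-relation to the oxygen on C2′ (O–C2′–C3′–C1–C2–CH3), so it can be held as the carbonyl of a six-membered aryl lactone (a 4-aryl-3,4-dihydrocoumarin) with C1 and C2 as ring atoms.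

## Logic of the disconnections

24 back to 23, then to 17 and 20 (17 from 16). Bonds cut: five O–benzyl bonds in place of the phenolic O–H bonds, then the C1′–C(=O) bond (and C1′–Br back to C1′–H). The ketone cannot coexist with the enolate and hydride steps that build the chain. Once the chain is on C3′, the free positions C1′ and C5′ lead to the same final structure, so there is no regiochemical question. The gain is that ring B and its tether leave as 20 and what remains (16) is a hydrocarbon-like core. The demand is acyl transfer without acid, because C1 can ionise, and a hydrogenolysis that spares the aryl ketone and the methyl ether.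

16 back to 12 (through 15, 14 and 13). Bonds cut: the C–H bonds of the two methyl groups on C2 and C3 that stand in place of C–O bonds. Both methyl carbons are raised to the carboxyl level, the one on C2 as a lactone carbonyl bonded to the oxygen on C2′ and the one on C3 as a benzyl ester. The 2,3-dimethylbutane thereby becomes a succinate whose central bond joins two α-carbonyl carbons, with C1 and C2 locked in a six-membered ring. The demand is exhaustive reduction to the 1,4-diol, capping of the freed phenol, and double deoxygenation, none of which may break a bond to C1, C2 or C3.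

12 back to 4 and 10 (key disconnection). Bond cut: C2–C3, the 8–8′ bond of the lignan unit. Both carbons are α to a carbonyl group and so of like (donor) polarity; the polarity of C3 is reversed by a triflate leaving group. In one sentence: the C2–C3 bond is made by SN2 union of the enolate of 4 with 10. That sentence does not fit the route drawn first, which joins C1 to ring A. The gain is that 12, with all carbons of the lignan unit and all three stereocentres, falls into two pieces of one stereocentre each. The demand is substitution with inversion at a secondary carbon by a hindered enolate, entering anti to the aryl group on the ring, in competition with elimination.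

4 back to 2 and 3, and 2 back to 1. Bonds cut: C1–ring C, then two O–benzyl bonds. C1 becomes the β-carbon of a coumarin, so a catalyst can set it in a conjugate arylation before any other centre exists. The gain is the flat, achiral 2. The demand is enantioface-selective aryl transfer to a peri-substituted, donor-substituted coumarin.

10 back to 9, 8 and 5. Bonds cut: O–S of the triflate, two O–benzyl bonds, then C–O exchanged for C–N at the stereocentre. C3, C4 and ring D with an α-heteroatom stereocentre are the skeleton of an aromatic amino acid, so the C3 centre is bought. The demand is diazotisation with net retention and triflate formation and use without racemisation.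

20 back to 18. Bond cut: the amide C–N bond. This is a routine activation of a commercial acid.

## Other disconnections considered

Alternative 1: the first idea is to cut C1–C3′. Forward, the benzylic alcohol (2R,3S)-1,4-bis(4-hydroxyphenyl)-2,3-dimethylbutan-1-ol A1 would be ionised to the para-quinone methide A2, which the dihydrochalcone A3 would capture in a Friedel–Crafts alkylation. A2 is planar at C1 and its two faces differ only through the neighbouring C2 (methyl against a branched alkyl), so acyclic 1,2-induction is the sole control and a mixture at C1 is expected. A3 offers two equivalent ring carbons and three hydroxyl groups, so double C-alkylation and O-alkylation compete. A1 itself needs a full lignan synthesis including the same diol-to-dimethyl reduction, so no steps are saved. The chosen plan fixes C1 by a catalyst and uses it to set C2 through a ring.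

Alternative 2: cut C1–C2 together with the lactone O–C(=O) bond. Forward, an ortho-quinone methide generated from benzhydrol A4 would undergo a catalytic enantioselective [4+2] annulation with a chiral ammonium or azolium enolate of acid A5, giving lactone A6 directly or after epimerisation at the lactone α-carbon. C3 would have to be set beforehand by a separate asymmetric step in A5. The annulation normally gives the 3,4-cis lactone, so a base epimerisation is added. The catalyst would have to override the β-stereocentre of a β-branched enolate. An ortho-quinone methide on a trioxygenated ring is strongly stabilised and a poor electrophile. The chosen plan replaces this catalyst-controlled event by a stereospecific SN2 and a ring-controlled alkylation, at a similar step count.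

Alternative 3: cut C2–C3 by a [3,3] shift. Forward, an Ireland–Claisen rearrangement of crotyl ester A7 would give acid A8. The chair transition state would relate C2 to C3 reliably, but the face of the ketene acetal would be chosen only by the open-chain C1 centre in the β-position, a weak bias. The vinyl group of A8 then has to lose one carbon and gain ring D (ozonolysis to an epimerisable α-branched aldehyde, aryl addition, deoxygenation) and the carboxyl group has to be reduced to methyl. That is at least five further steps on the longest line, against three in the chosen plan for the same carbons.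

Key step: step 6

Remark: the 4S sense of (S)-SEGPHOS in step 2 is assigned by analogy with simple coumarins; the enantiomeric ligand is used if the facial preference proves opposite. After step 6 no bond to C1, C2 or C3 is made or broken; later changes of R/S descriptors reflect CIP priorities only.

## Steps

Step 1
Reactants: 1 5,7-dihydroxy-2H-chromen-2-one
Product: 2 5,7-bis(benzyloxy)-2H-chromen-2-one
Conditions: BnBr (2.4 equiv), K2CO3, DMF, 60 °C
Reagents that add atoms: benzyl bromide, BrCc1ccccc1
Why: Williamson ether synthesis on the two phenols; the coumarin lactone is inert to carbonate under anhydrous conditions.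

Step 2
Reactants: 2 5,7-bis(benzyloxy)-2H-chromen-2-one; 3 [4-(benzyloxy)phenyl]boronic acid
Product: 4 (4S)-5,7-bis(benzyloxy)-4-[4-(benzyloxy)phenyl]-3,4-dihydro-2H-chromen-2-one
Conditions: Rh(acac)(C2H4)2 (3 mol %), (S)-SEGPHOS (3.3 mol %), 3 (4 equiv, in portions), 1,4-dioxane/H2O 10:1, 60 °C
Reagents that add atoms: none
Why: Rhodium-catalysed asymmetric 1,4-addition of an arylboronic acid to a coumarin (Hayashi–Miyaura reaction): transmetalation gives an aryl complex of monovalent rhodium, the C3=C4 bond inserts, and water protonates the resulting oxa-π-allyl species. The stereocentre at C4 of the lactone (C1 of the target) is set by the chiral bisphosphine, which selects one face of the planar coumarin.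

Step 3
Reactants: 5 L-tyrosine
Product: 8 (2S)-2-hydroxy-3-(4-hydroxyphenyl)propanoic acid, via diazonium carboxylate 6 (not isolated), via α-lactone 7 (not isolated)
Conditions: NaNO2, 1 M aq. H2SO4, 0 °C to rt
Reagents that add atoms: water, O
Why: Diazotisation of an α-amino acid: nitrosation gives diazonium 6, the neighbouring carboxylate expels N2 with inversion to α-lactone 7, and water opens 7 with a second inversion. The net result is retention, so the S centre of 5 becomes the S centre of 8.

Step 4
Reactants: 8 (2S)-2-hydroxy-3-(4-hydroxyphenyl)propanoic acid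
Product: 9 benzyl (2S)-3-[4-(benzyloxy)phenyl]-2-hydroxypropanoate
Conditions: BnBr (2.2 equiv), K2CO3, DMF, rt
Reagents that add atoms: benzyl bromide, BrCc1ccccc1
Why: Carbonate ionises only the carboxylic acid and the phenol, and both are benzylated by SN2 (ester alkylation and Williamson ether synthesis). The secondary alcohol and its stereocentre are untouched.

Step 5
Reactants: 9 benzyl (2S)-3-[4-(benzyloxy)phenyl]-2-hydroxypropanoate
Product: 10 benzyl (2S)-3-[4-(benzyloxy)phenyl]-2-{[(trifluoromethyl)sulfonyl]oxy}propanoate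
Conditions: Tf2O, 2,6-lutidine, CH2Cl2, −78 to −20 °C; short silica plug, used at once
Reagents that add atoms: trifluoromethanesulfonic anhydride, O=S(=O)(OS(=O)(=O)C(F)(F)F)C(F)(F)F
Why: O-sulfonylation of a secondary alcohol with a hindered base at low temperature. The C–O bond at the stereocentre is not broken, so the configuration is retained, and the adjacent ester disfavours ionisation of the triflate.

Step 6
Reactants: 4 (4S)-5,7-bis(benzyloxy)-4-[4-(benzyloxy)phenyl]-3,4-dihydro-2H-chromen-2-one; 10 benzyl (2S)-3-[4-(benzyloxy)phenyl]-2-{[(trifluoromethyl)sulfonyl]oxy}propanoate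
Product: 12 benzyl (2S)-3-[4-(benzyloxy)phenyl]-2-{(3S,4S)-5,7-bis(benzyloxy)-4-[4-(benzyloxy)phenyl]-2-oxo-3,4-dihydro-2H-chromen-3-yl}propanoate, via lithium enolate 11 (not isolated)
Conditions: LiN(SiMe3)2 (1.05 equiv), THF, −78 °C; then 10 (1.3 equiv) in THF, −78 to −40 °C; AcOH quench at −78 °C
Reagents that add atoms: none
Why: Deprotonation of 4 at C3 gives the planar lithium enolate 11, whose C3 attacks the triflate-bearing carbon of 10 in an SN2 displacement; the closest known reaction type is enolate alkylation by α-sulfonyloxy esters, the established polar entry to 2,3-disubstituted succinates. The step closes no ring and forms only the C2–C3 bond of the target, joining two α-carbonyl carbons of like polarity through polarity reversal at C3. The ester next to the leaving group accelerates SN2 and suppresses ionisation, so C3 of the target arises by clean inversion of the tyrosine-derived centre: the (2S)-triflate gives the (2S)-propanoate, the descriptor being unchanged only because the priorities change. The new centre at lactone C3 (C2 of the target) is set by the existing C4 centre: the peri 5-benzyloxy group pushes the C4 aryl pseudo-axial, it shields one enolate face, and the electrophile enters anti to it to give the 3,4-trans lactone, which is also the more stable isomer. The step needs C- over O-alkylation (soft secondary carbon electrophile, lithium counter-ion), substitution over E2 loss of triflic acid towards the cinnamate (low temperature, no excess base, a delocalised and weakly basic aryl-ester enolate), and no epimerisation of either α-centre (acidic quench at −78 °C). Both partners are single enantiomers, so a mismatch can lower only the rate and not the stereochemical outcome, which is fixed by inversion and by the ring.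

Step 7
Reactants: 12 benzyl (2S)-3-[4-(benzyloxy)phenyl]-2-{(3S,4S)-5,7-bis(benzyloxy)-4-[4-(benzyloxy)phenyl]-2-oxo-3,4-dihydro-2H-chromen-3-yl}propanoate
Product: 13 (2S,3S)-2-[4-(benzyloxy)benzyl]-3-{(S)-[2,4-bis(benzyloxy)-6-hydroxyphenyl][4-(benzyloxy)phenyl]methyl}butane-1,4-diol
Conditions: LiAlH4 (3 equiv), THF, 0 °C to rt; aq. potassium sodium tartrate
Reagents that add atoms: none
Why: Hydride reduction of the aryl lactone and the benzyl ester to primary alcohols, which frees the ring-A phenol. No bond to a stereocentre is broken and reduction outruns enolisation, so the three centres are kept.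

Step 8
Reactants: 13 (2S,3S)-2-[4-(benzyloxy)benzyl]-3-{(S)-[2,4-bis(benzyloxy)-6-hydroxyphenyl][4-(benzyloxy)phenyl]methyl}butane-1,4-diol
Product: 14 (2S,3S)-2-[4-(benzyloxy)benzyl]-3-{(S)-[4-(benzyloxy)phenyl][2,4,6-tris(benzyloxy)phenyl]methyl}butane-1,4-diol
Conditions: BnBr (1.2 equiv), K2CO3, acetone, reflux
Reagents that add atoms: benzyl bromide, BrCc1ccccc1
Why: Williamson ether synthesis; only the phenol is acidic enough for carbonate. Capping it prevents O-alkylation to a chroman in the next two steps.

Step 9
Reactants: 14 (2S,3S)-2-[4-(benzyloxy)benzyl]-3-{(S)-[4-(benzyloxy)phenyl][2,4,6-tris(benzyloxy)phenyl]methyl}butane-1,4-diol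
Product: 15 (2S,3S)-2-[4-(benzyloxy)benzyl]-3-{(S)-[4-(benzyloxy)phenyl][2,4,6-tris(benzyloxy)phenyl]methyl}butane-1,4-diyl dimethanesulfonate
Conditions: MsCl (3 equiv), Et3N (4 equiv), CH2Cl2, −10 to 0 °C
Reagents that add atoms: methanesulfonyl chloride, CS(=O)(=O)Cl
Why: Sulfonylation of both primary alcohols is fast at low temperature with excess reagent, so the second hydroxyl is capped before it can displace the first mesylate to form a tetrahydrofuran.

Step 10
Reactants: 15 (2S,3S)-2-[4-(benzyloxy)benzyl]-3-{(S)-[4-(benzyloxy)phenyl][2,4,6-tris(benzyloxy)phenyl]methyl}butane-1,4-diyl dimethanesulfonate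
Product: 16 1,3,5-tris(benzyloxy)-2-{(1S,2R,3S)-1,4-bis[4-(benzyloxy)phenyl]-2,3-dimethylbutyl}benzene
Conditions: LiEt3BH (5 equiv), THF, 0 °C to reflux
Reagents that add atoms: none
Why: SN2 displacement of the two primary mesylates by hydride, the standard diol-to-dimethyl sequence of lignan chemistry, turns both CH2O groups into the C2 and C3 methyl groups. The stereocentres are β to the reacting carbons and unaffected.

Step 11
Reactants: 16 1,3,5-tris(benzyloxy)-2-{(1S,2R,3S)-1,4-bis[4-(benzyloxy)phenyl]-2,3-dimethylbutyl}benzene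
Product: 17 1,3,5-tris(benzyloxy)-2-bromo-4-{(1S,2R,3S)-1,4-bis[4-(benzyloxy)phenyl]-2,3-dimethylbutyl}benzene
Conditions: NBS (1.0 equiv), CH2Cl2, −40 to 0 °C, dark
Reagents that add atoms: N-bromosuccinimide, O=C1CCC(=O)N1Br
Why: Electrophilic aromatic bromination. The trialkoxy ring A is by far the most nucleophilic arene and its two free positions are equivalent, so a single monobromide is expected.

Step 12
Reactants: 18 3-(4-methoxyphenyl)propanoic acid
Product: 20 N-methoxy-3-(4-methoxyphenyl)-N-methylpropanamide, via acyl imidazole 19 (not isolated)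
Conditions: 1,1′-carbonyldiimidazole, CH2Cl2, rt; then MeNH(OMe)·HCl, rt
Reagents that add atoms: N,O-dimethylhydroxylamine hydrochloride, CNOC.Cl
Why: Activation of the acid as acyl imidazole 19 with loss of CO2, then aminolysis to the N-methoxy-N-methylamide; routine amide formation.

Step 13
Reactants: 17 1,3,5-tris(benzyloxy)-2-bromo-4-{(1S,2R,3S)-1,4-bis[4-(benzyloxy)phenyl]-2,3-dimethylbutyl}benzene; 20 N-methoxy-3-(4-methoxyphenyl)-N-methylpropanamide
Product: 23 1-{2,4,6-tris(benzyloxy)-3-[(1S,2R,3S)-1,4-bis[4-(benzyloxy)phenyl]-2,3-dimethylbutyl]phenyl}-3-(4-methoxyphenyl)propan-1-one, via aryllithium 21 (not isolated), via lithium hemiaminal adduct 22 (not isolated)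
Conditions: n-BuLi (1.05 equiv), THF, −78 °C; then 20 (1.3 equiv), −78 to 0 °C; 1 M aq. HCl, 0 °C
Reagents that add atoms: none
Why: Bromine–lithium exchange gives aryllithium 21, which adds to the N-methoxy-N-methylamide; the chelated adduct 22 does not collapse until the quench, so the ketone forms without over-addition. The medium stays basic or only briefly and coldly acidic, so the acid-labile C1–C3′ bond is not ionised.

Step 14
Reactants: 23 1-{2,4,6-tris(benzyloxy)-3-[(1S,2R,3S)-1,4-bis[4-(benzyloxy)phenyl]-2,3-dimethylbutyl]phenyl}-3-(4-methoxyphenyl)propan-1-one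
Product: 24 1-{3-[(1S,2R,3S)-1,4-bis(4-hydroxyphenyl)-2,3-dimethylbutyl]-2,4,6-trihydroxyphenyl}-3-(4-methoxyphenyl)propan-1-one
Conditions: H2 (1 atm), 10% Pd/C, EtOAc/MeOH 1:1, rt
Reagents that add atoms: none
Why: Hydrogenolysis of five benzyl aryl ethers. The methyl ether is inert, the doubly ortho-oxygenated aryl ketone is a poor substrate for reduction, and no stereocentre is affected.

## Compound list

1 | 5,7-dihydroxy-2H-chromen-2-one | O=c1ccc2c(O)cc(O)cc2o1 | starting material
2 | 5,7-bis(benzyloxy)-2H-chromen-2-one | O=c1ccc2c(OCc3ccccc3)cc(OCc3ccccc3)cc2o1 | intermediate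
3 | [4-(benzyloxy)phenyl]boronic acid | OB(O)c1ccc(OCc2ccccc2)cc1 | starting material
4 | (4S)-5,7-bis(benzyloxy)-4-[4-(benzyloxy)phenyl]-3,4-dihydro-2H-chromen-2-one | O=C1C[C@@H](c2ccc(OCc3ccccc3)cc2)c2c(OCc3ccccc3)cc(OCc3ccccc3)cc2O1 | intermediate
5 | L-tyrosine | N[C@@H](Cc1ccc(O)cc1)C(=O)O | starting material
6 | (1S)-1-carboxylato-2-(4-hydroxyphenyl)ethane-1-diazonium (diazonium carboxylate) | N#[N+][C@@H](Cc1ccc(O)cc1)C(=O)[O-] | intermediate (not isolated)
7 | (3R)-3-(4-hydroxybenzyl)oxiran-2-one (α-lactone) | O=C1O[C@@H]1Cc1ccc(O)cc1 | intermediate (not isolated)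
8 | (2S)-2-hydroxy-3-(4-hydroxyphenyl)propanoic acid | O[C@@H](Cc1ccc(O)cc1)C(=O)O | intermediate
9 | benzyl (2S)-3-[4-(benzyloxy)phenyl]-2-hydroxypropanoate | O[C@@H](Cc1ccc(OCc2ccccc2)cc1)C(=O)OCc1ccccc1 | intermediate
10 | benzyl (2S)-3-[4-(benzyloxy)phenyl]-2-{[(trifluoromethyl)sulfonyl]oxy}propanoate | O=S(=O)(O[C@@H](Cc1ccc(OCc2ccccc2)cc1)C(=O)OCc1ccccc1)C(F)(F)F | intermediate
11 | lithium (4S)-5,7-bis(benzyloxy)-4-[4-(benzyloxy)phenyl]-4H-chromen-2-olate | [Li]OC1=C[C@@H](c2ccc(OCc3ccccc3)cc2)c2c(OCc3ccccc3)cc(OCc3ccccc3)cc2O1 | intermediate (not isolated)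
12 | benzyl (2S)-3-[4-(benzyloxy)phenyl]-2-{(3S,4S)-5,7-bis(benzyloxy)-4-[4-(benzyloxy)phenyl]-2-oxo-3,4-dihydro-2H-chromen-3-yl}propanoate | O=C1Oc2cc(OCc3ccccc3)cc(OCc3ccccc3)c2[C@H](c2ccc(OCc3ccccc3)cc2)[C@H]1[C@@H](C(=O)OCc1ccccc1)Cc1ccc(OCc2ccccc2)cc1 | intermediate
13 | (2S,3S)-2-[4-(benzyloxy)benzyl]-3-{(S)-[2,4-bis(benzyloxy)-6-hydroxyphenyl][4-(benzyloxy)phenyl]methyl}butane-1,4-diol | Oc1cc(OCc2ccccc2)cc(OCc2ccccc2)c1[C@H](c1ccc(OCc2ccccc2)cc1)[C@H](CO)[C@@H](CO)Cc1ccc(OCc2ccccc2)cc1 | intermediate
14 | (2S,3S)-2-[4-(benzyloxy)benzyl]-3-{(S)-[4-(benzyloxy)phenyl][2,4,6-tris(benzyloxy)phenyl]methyl}butane-1,4-diol | c1ccccc1COc1cc(OCc2ccccc2)cc(OCc2ccccc2)c1[C@H](c1ccc(OCc2ccccc2)cc1)[C@H](CO)[C@@H](CO)Cc1ccc(OCc2ccccc2)cc1 | intermediate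
15 | (2S,3S)-2-[4-(benzyloxy)benzyl]-3-{(S)-[4-(benzyloxy)phenyl][2,4,6-tris(benzyloxy)phenyl]methyl}butane-1,4-diyl dimethanesulfonate | c1ccccc1COc1cc(OCc2ccccc2)cc(OCc2ccccc2)c1[C@H](c1ccc(OCc2ccccc2)cc1)[C@H](COS(C)(=O)=O)[C@@H](COS(C)(=O)=O)Cc1ccc(OCc2ccccc2)cc1 | intermediate
16 | 1,3,5-tris(benzyloxy)-2-{(1S,2R,3S)-1,4-bis[4-(benzyloxy)phenyl]-2,3-dimethylbutyl}benzene | c1ccccc1COc1cc(OCc2ccccc2)cc(OCc2ccccc2)c1[C@H](c1ccc(OCc2ccccc2)cc1)[C@H](C)[C@@H](C)Cc1ccc(OCc2ccccc2)cc1 | intermediate
17 | 1,3,5-tris(benzyloxy)-2-bromo-4-{(1S,2R,3S)-1,4-bis[4-(benzyloxy)phenyl]-2,3-dimethylbutyl}benzene | Brc1c(OCc2ccccc2)cc(OCc2ccccc2)c([C@H](c2ccc(OCc3ccccc3)cc2)[C@H](C)[C@@H](C)Cc2ccc(OCc3ccccc3)cc2)c1OCc1ccccc1 | intermediate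
18 | 3-(4-methoxyphenyl)propanoic acid | COc1ccc(CCC(=O)O)cc1 | starting material
19 | 1-(1H-imidazol-1-yl)-3-(4-methoxyphenyl)propan-1-one (acyl imidazole) | COc1ccc(CCC(=O)n2ccnc2)cc1 | intermediate (not isolated)
20 | N-methoxy-3-(4-methoxyphenyl)-N-methylpropanamide | COc1ccc(CCC(=O)N(C)OC)cc1 | intermediate
21 | {2,4,6-tris(benzyloxy)-3-[(1S,2R,3S)-1,4-bis[4-(benzyloxy)phenyl]-2,3-dimethylbutyl]phenyl}lithium | [Li]c1c(OCc2ccccc2)cc(OCc2ccccc2)c([C@H](c2ccc(OCc3ccccc3)cc2)[C@H](C)[C@@H](C)Cc2ccc(OCc3ccccc3)cc2)c1OCc1ccccc1 | intermediate (not isolated)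
22 | lithium 1-{2,4,6-tris(benzyloxy)-3-[(1S,2R,3S)-1,4-bis[4-(benzyloxy)phenyl]-2,3-dimethylbutyl]phenyl}-1-[methoxy(methyl)amino]-3-(4-methoxyphenyl)propan-1-olate (either configuration at the new carbon) | COc1ccc(CCC(O[Li])(N(C)OC)c2c(OCc3ccccc3)cc(OCc3ccccc3)c([C@H](c3ccc(OCc4ccccc4)cc3)[C@H](C)[C@@H](C)Cc3ccc(OCc4ccccc4)cc3)c2OCc2ccccc2)cc1 | intermediate (not isolated)
23 | 1-{2,4,6-tris(benzyloxy)-3-[(1S,2R,3S)-1,4-bis[4-(benzyloxy)phenyl]-2,3-dimethylbutyl]phenyl}-3-(4-methoxyphenyl)propan-1-one | COc1ccc(CCC(=O)c2c(OCc3ccccc3)cc(OCc3ccccc3)c([C@H](c3ccc(OCc4ccccc4)cc3)[C@H](C)[C@@H](C)Cc3ccc(OCc4ccccc4)cc3)c2OCc2ccccc2)cc1 | intermediate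
24 | 1-{3-[(1S,2R,3S)-1,4-bis(4-hydroxyphenyl)-2,3-dimethylbutyl]-2,4,6-trihydroxyphenyl}-3-(4-methoxyphenyl)propan-1-one | COc1ccc(CCC(=O)c2c(O)cc(O)c([C@H](c3ccc(O)cc3)[C@H](C)[C@@H](C)Cc3ccc(O)cc3)c2O)cc1 | target

## Step count and least certain steps

Total step count: 14. Longest linear sequence: 11 steps (from 5 through steps 3, 4, 5, 6, 7, 8, 9, 10, 11, 13 and 14 to 24).

**Step 6 (key step).** The most likely failure is base-induced elimination of triflic acid from 10 outrunning substitution, because the β-hydrogens are benzylic. Bond formation between two secondary carbons may also be slow. The fallback joins the same two carbons by one-electron chemistry with no leaving group. It sets out from 4 and comes back at 13.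
- Commercial 3-[4-(benzyloxy)phenyl]propanoic acid is coupled to commercial (4R)-4-benzyl-1,3-oxazolidin-2-one (pivaloyl chloride, Et3N, LiCl, THF) to give the imide (4R)-4-benzyl-3-{3-[4-(benzyloxy)phenyl]propanoyl}-1,3-oxazolidin-2-one F1.
- The lithium enolates of 4 and of F1 (LiN(SiMe3)2, THF, −78 °C) are combined and oxidised with Fe(acac)3 (trivalent iron) in an intermolecular oxidative enolate heterocoupling.
- The auxiliary is expected to shield one face of the imide partner and the C4 aryl one face of the lactone partner, leading to the coupled imide lactone (4R)-4-benzyl-3-[(2S)-3-[4-(benzyloxy)phenyl]-2-{(3S,4S)-5,7-bis(benzyloxy)-4-[4-(benzyloxy)phenyl]-2-oxo-3,4-dihydro-2H-chromen-3-yl}propanoyl]-1,3-oxazolidin-2-one F2.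
- LiBH4 in THF/MeOH then reduces lactone and imide together to 13 and releases the auxiliary.

**Step 2.** Carbometalation may be slow because of the peri benzyloxy group and the donor-substituted enoate, so protodeboronation could consume the aryl donor and enantioface selection could erode. The fallback gives up catalysis for a racemic addition and a resolution. It sets out from 2 and comes back at 4.
- Commercial 4-(benzyloxy)phenylmagnesium bromide with CuBr·SMe2 and Me3SiCl in THF (−78 to 0 °C) adds to 2 to give racemic 5,7-bis(benzyloxy)-4-[4-(benzyloxy)phenyl]-3,4-dihydro-2H-chromen-2-one F3.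
- Aminolysis with (1S)-1-phenylethanamine opens the aryl lactone to two diastereomeric phenol amides, which are separated by crystallisation or chromatography.
- The isomer (3S)-3-[2,4-bis(benzyloxy)-6-hydroxyphenyl]-3-[4-(benzyloxy)phenyl]-N-[(1S)-1-phenylethyl]propanamide F4 is relactonised with TsOH in toluene at reflux to 4, releasing the amine.

**Step 11.** Ipso attack at C3′ followed by loss of the stabilised benzylic cation (bromodealkylation), or a second bromination, may compete with monobromination. The fallback acylates directly, without halogenation or metalation. It sets out from 16 and comes back at 23.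
- 18 is treated with (CF3CO)2O in CH2Cl2 at 0 °C to form the mixed anhydride 3-(4-methoxyphenyl)propanoic trifluoroacetic anhydride F5.
- F5 acylates ring A of 16 in a Friedel–Crafts reaction at one of its two equivalent positions.
- Short contact time at low temperature limits acid exposure of C1.

**Step 13.** Proton transfer from the α-CH2 of 20 to the hindered aryllithium, or migration of the anion to a benzylic ether position, may win over addition. The fallback moves the acylation to the unprotected stage. It sets out from 16 and comes back at 24.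
- Hydrogenolysis (H2, 10% Pd/C, EtOAc/MeOH) gives 2-[(1S,2R,3S)-1,4-bis(4-hydroxyphenyl)-2,3-dimethylbutyl]benzene-1,3,5-triol F6.
- A Houben–Hoesch reaction with commercial 3-(4-methoxyphenyl)propanenitrile (ZnCl2, HCl gas, Et2O, 0 °C) gives the ketiminium chloride 1-{3-[(1S,2R,3S)-1,4-bis(4-hydroxyphenyl)-2,3-dimethylbutyl]-2,4,6-trihydroxyphenyl}-3-(4-methoxyphenyl)propan-1-iminium chloride F7.
- Mild aqueous hydrolysis of F7 gives 24. The two free positions of ring A are equivalent and the other rings are far less nucleophilic.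

## Further compounds

F1 | step 6 | (4R)-4-benzyl-3-{3-[4-(benzyloxy)phenyl]propanoyl}-1,3-oxazolidin-2-one | O=C(CCc1ccc(OCc2ccccc2)cc1)N1[C@H](Cc2ccccc2)COC1=O
F2 | step 6 | (4R)-4-benzyl-3-[(2S)-3-[4-(benzyloxy)phenyl]-2-{(3S,4S)-5,7-bis(benzyloxy)-4-[4-(benzyloxy)phenyl]-2-oxo-3,4-dihydro-2H-chromen-3-yl}propanoyl]-1,3-oxazolidin-2-one | O=C1Oc2cc(OCc3ccccc3)cc(OCc3ccccc3)c2[C@H](c2ccc(OCc3ccccc3)cc2)[C@H]1[C@@H](C(=O)N1[C@H](Cc2ccccc2)COC1=O)Cc1ccc(OCc2ccccc2)cc1
F3 | step 2 | racemic 5,7-bis(benzyloxy)-4-[4-(benzyloxy)phenyl]-3,4-dihydro-2H-chromen-2-one | O=C1CC(c2ccc(OCc3ccccc3)cc2)c2c(OCc3ccccc3)cc(OCc3ccccc3)cc2O1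
F4 | step 2 | (3S)-3-[2,4-bis(benzyloxy)-6-hydroxyphenyl]-3-[4-(benzyloxy)phenyl]-N-[(1S)-1-phenylethyl]propanamide | C[C@H](NC(=O)C[C@@H](c1ccc(OCc2ccccc2)cc1)c1c(O)cc(OCc2ccccc2)cc1OCc1ccccc1)c1ccccc1
F5 | step 11 | 3-(4-methoxyphenyl)propanoic trifluoroacetic anhydride | COc1ccc(CCC(=O)OC(=O)C(F)(F)F)cc1
F6 | step 13 | 2-[(1S,2R,3S)-1,4-bis(4-hydroxyphenyl)-2,3-dimethylbutyl]benzene-1,3,5-triol | Oc1cc(O)cc(O)c1[C@H](c1ccc(O)cc1)[C@H](C)[C@@H](C)Cc1ccc(O)cc1
F7 | step 13 | 1-{3-[(1S,2R,3S)-1,4-bis(4-hydroxyphenyl)-2,3-dimethylbutyl]-2,4,6-trihydroxyphenyl}-3-(4-methoxyphenyl)propan-1-iminium chloride | COc1ccc(CCC(=[NH2+])c2c(O)cc(O)c([C@H](c3ccc(O)cc3)[C@H](C)[C@@H](C)Cc3ccc(O)cc3)c2O)cc1.[Cl-]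
A1 | alternative 1 | (2R,3S)-1,4-bis(4-hydroxyphenyl)-2,3-dimethylbutan-1-ol (either configuration at C1) | OC(c1ccc(O)cc1)[C@H](C)[C@@H](C)Cc1ccc(O)cc1
A2 | alternative 1 | 4-[(2R,3S)-4-(4-hydroxyphenyl)-2,3-dimethylbutylidene]cyclohexa-2,5-dien-1-one | O=C1C=CC(=C[C@H](C)[C@@H](C)Cc2ccc(O)cc2)C=C1
A3 | alternative 1 | 3-(4-methoxyphenyl)-1-(2,4,6-trihydroxyphenyl)propan-1-one | COc1ccc(CCC(=O)c2c(O)cc(O)cc2O)cc1
A4 | alternative 2 | racemic [2,4-bis(benzyloxy)-6-hydroxyphenyl][4-(benzyloxy)phenyl]methanol | OC(c1ccc(OCc2ccccc2)cc1)c1c(O)cc(OCc2ccccc2)cc1OCc1ccccc1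
A5 | alternative 2 | (3S)-4-[4-(benzyloxy)phenyl]-3-methylbutanoic acid | OC(=O)C[C@@H](C)Cc1ccc(OCc2ccccc2)cc1
A6 | alternative 2 | (3R,4S)-5,7-bis(benzyloxy)-4-[4-(benzyloxy)phenyl]-3-{(2S)-1-[4-(benzyloxy)phenyl]propan-2-yl}-3,4-dihydro-2H-chromen-2-one | O=C1Oc2cc(OCc3ccccc3)cc(OCc3ccccc3)c2[C@H](c2ccc(OCc3ccccc3)cc2)[C@H]1[C@@H](C)Cc1ccc(OCc2ccccc2)cc1
A7 | alternative 3 | (2E)-but-2-en-1-yl (3S)-3-[4-(benzyloxy)phenyl]-3-[2,4,6-tris(benzyloxy)phenyl]propanoate | C/C=C/COC(=O)C[C@@H](c1ccc(OCc2ccccc2)cc1)c1c(OCc2ccccc2)cc(OCc2ccccc2)cc1OCc1ccccc1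
A8 | alternative 3 | (2R,3S)-2-{(S)-[4-(benzyloxy)phenyl][2,4,6-tris(benzyloxy)phenyl]methyl}-3-methylpent-4-enoic acid | c1ccccc1COc1cc(OCc2ccccc2)cc(OCc2ccccc2)c1[C@H](c1ccc(OCc2ccccc2)cc1)[C@H](C(=O)O)[C@@H](C)C=C
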